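(The constants belong to no real substance; the result is computed.)

Product in this flask is what remains of the charge once two debts are paid, so a repeat of the run is best watched through those debts.

- violet: starting material 0.30 M; protic impurity 0.0150 M; free catalyst 4.5 mM; temperature 48 °C; time 1.0 h
- ochre: starting material 0.30 M; protic impurity 0.0150 M; free catalyst 4.5 mM; temperature 40 °C; time 1.0 h

    starting material + protic impurity → quenched substrate (k1 = 1.1 M⁻¹ min⁻¹, Ea1 = 58.0 kJ mol⁻¹)
    free catalyst + product → spent catalyst (k2 = 0.028 M⁻¹ min⁻¹, Ea2 = 83.0 kJ mol⁻¹)
    starting material + free catalyst → catalyst intermediate (k3 = 15 M⁻¹ min⁻¹, Ea3 = 60.0 kJ mol⁻¹)
    catalyst intermediate → free catalyst + product (k4 = 92 min⁻¹, Ea4 = 77.0 kJ mol⁻¹)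
    (constants at 40 °C)

1. which of these there is most of at the end, counted by the starting material in it, violet (catalyst intermediate / starting material / product)
2. which of these there is most of at the end, counted by the starting material in it, ochre (catalyst intermediate / starting material / product)
3. amount of the one of these that there is most of at the end, in percent of the starting material charged, violet
4. amount of the one of these that there is most of at the end, in percent of the starting material charged, ochre

- the constants hold at 40 °C; other temperatures follow from the activation energies

Follow one molecule of starting material. Its first fork is free catalyst or protic impurity, and each rate constant times its partner's concentration gives a pseudo-first-order rate for that road. At the start in ochre the catalyst road is taken 4.1 times as often as the other, but that ratio does not measure the loss, since the impurity is the smaller charge. Seen from the impurity, starting material is plentiful. One impurity molecule lasts about 3.03 min, a shorter time than the 14.8 min a starting-material molecule lasts on the catalyst road. So we book the impurity's charge as lost starting material, one for one: 5.00%.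

The second fork belongs to the product, which may stay free or bind free catalyst as spent catalyst. For one product molecule this is slow, with a half-life of 92 h in ochre, longer than the 1.0 h run. One catalyst molecule, among product approaching 0.30 M, lasts about 1.98 h at 40 °C, so this debt falls due within hours, and each spent catalyst holds one product: 1.50%.

Taking both from the charge leaves 93.5%. This is the plateau yield: the product, in percent of the starting material charged, once impurity and catalyst have each taken their one-for-one share.

| Entry | What it does | Share of the charge |
|---|---|---|
| protic impurity | takes starting material | 5.00% |
| free catalyst | holds product | 1.50% |
| plateau yield | what remains | 93.5% |

Before that end, the balance puts product at the plateau minus the starting material still unconverted, plus the free catalyst not yet spent and the protic impurity still unbound, all in percent of the charge. Violet and ochre share their charges, so we commit to one plateau for both; the distance from it at the hour we do not reckon by hand.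

The forecast names product for violet and product for ochre, with 94.3% (93.3% to 94.9%) and 92% (90.5% to 93.3%). Its ground is this: “Product poisoning slows the catalyst but does not kill it within the hour”. Its violet figure stands above our plateau, and its ochre figure below.

The flasks give product as the largest in both, 93.5% in violet and 91.7% in ochre, each inside the forecast's range. Violet at the hour holds 0.622% starting material against free catalyst worth 0.615% of the charge, so in the balance the two nearly cancel and violet's product stands at the plateau figure, and a reading ten times later barely differs. Ochre at the hour holds 2.87% starting material against free catalyst worth 1.05% of the charge, which in the balance puts ochre's product 1.8 percentage points below the plateau. Left standing, ochre's product reads 93.5% after 10.0 h.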